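**Retrosynthetic overview**
1. The target comes from its C10,C13-diol by a final double acetylation.
2. The diol comes from an open-chain (Z)-enal/enol triflate: an electrochemical chromium–nickel alkenylation closes the ten-membered carbocycle at C6–C7 first, then the C6 alkoxide closes the butenolide (C6 is set here).
3. The enol triflate (C11–C13 unit) comes from a β-keto ester, made from the C7 aldehyde and a serine-derived diazo ester.
4. The C1 ketone and the C3–C4 bond come from a cyclopropanol (Kulinkovich reaction on the lactone; C2 and C3 from EtMgBr) coupled with a (Z)-alkenyl iodide made from but-2-yn-1-ol.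
5. C8 is bought as (S)-5-(hydroxymethyl)butyrolactone (from L-glutamic acid); C10 is set by enolate hydroxylation anti to the C5 side chain.

Assumption: germacrane numbering is used for all intermediates (C1 ring ketone, C4=C5 ring alkene, C6 lactone carbinol, C7=C11 butenolide alkene, C8 methacrylate carbinol, C10 acetoxy carbon, C12 lactone carbonyl, C13 acetoxymethyl carbon, C14 and C15 methyls).

**Route**

Step 1
Reactants: 1 (S)-5-(hydroxymethyl)dihydrofuran-2(3H)-one
Product: 2 (S)-5-{[(triethylsilyl)oxy]methyl}dihydrofuran-2(3H)-one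
Conditions: Et3SiCl, imidazole, CH2Cl2, 0 °C to rt
Reagents that add atoms: chlorotriethylsilane (CC[Si](Cl)(CC)CC)
Why: Routine silyl ether protection of the primary alcohol; the triethylsilyl group survives the enolate and organometallic steps, is later oxidised off directly under Swern conditions, and the bought C8 centre is untouched.

Step 2
Reactants: 2 (S)-5-{[(triethylsilyl)oxy]methyl}dihydrofuran-2(3H)-one
Product: 3 (3R,5S)-3-methyl-5-{[(triethylsilyl)oxy]methyl}dihydrofuran-2(3H)-one (trans, a little cis epimer carried on)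
Conditions: LiN(iPr)2, THF, −78 °C; MeI, −78 to −40 °C
Reagents that add atoms: iodomethane (CI)
Why: Lithium enolate alkylation of the γ-lactone (methyl enters anti to the C5 side chain); the C3 configuration does not matter because this centre is enolised again in step 3.

Step 3
Reactants: 3 (3R,5S)-3-methyl-5-{[(triethylsilyl)oxy]methyl}dihydrofuran-2(3H)-one
Product: 5 (3R,5S)-3-methyl-3-[(triethylsilyl)oxy]-5-{[(triethylsilyl)oxy]methyl}dihydrofuran-2(3H)-one, via sodium lactone alkoxide 4 (not isolated)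
Conditions: NaN(SiMe3)2, THF, −78 °C; 3-phenyl-2-(phenylsulfonyl)oxaziridine; then Et3SiCl, −78 °C to rt
Reagents that add atoms: 3-phenyl-2-(phenylsulfonyl)oxaziridine (O=S(=O)(c1ccccc1)N1OC1c1ccccc1); chlorotriethylsilane (CC[Si](Cl)(CC)CC)
Why: Davis enolate hydroxylation: the planar sodium enolate is oxidised on the face anti to the C5 silyloxymethyl group, so the new oxygen is trans to it and C10 is fixed as (R) under control of the bought C8 centre; the tertiary alkoxide is capped in the same flask.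

Step 4
Reactants: 5 (3R,5S)-3-methyl-3-[(triethylsilyl)oxy]-5-{[(triethylsilyl)oxy]methyl}dihydrofuran-2(3H)-one
Product: 6 1-{(2R,4S)-4-hydroxy-2,5-bis[(triethylsilyl)oxy]pentan-2-yl}cyclopropan-1-ol
Conditions: EtMgBr (3 equiv), Ti(OiPr)4 (1 equiv), THF, 0 °C to rt
Reagents that add atoms: ethylmagnesium bromide (CC[Mg]Br)
Why: Kulinkovich cyclopropanation: the titanacyclopropane made from EtMgBr and Ti(OiPr)4 adds twice to the lactone carbonyl, turning C1 into a cyclopropanol that carries C2 and C3 and freeing the C8 hydroxyl, without touching either stereocentre.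

Step 5
Reactants: 7 but-2-yn-1-ol
Product: 9 (Z)-3-iodobut-2-en-1-ol, via sodium oxaluminolide 8 (not isolated)
Conditions: NaAlH2(OCH2CH2OCH3)2, THF, 0 °C to rt; then I2, −78 to 0 °C
Reagents that add atoms: iodine (II)
Why: Hydroxyl-directed trans-hydroalumination of the propargylic alcohol, then iodinolysis of the C–Al bond with retention, gives only the (Z)-iodide and so fixes the geometry of the future C4=C5 ring alkene.

Step 6
Reactants: 9 (Z)-3-iodobut-2-en-1-ol
Product: 10 (Z)-triethyl[(3-iodobut-2-en-1-yl)oxy]silane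
Conditions: Et3SiCl, imidazole, CH2Cl2, 0 °C
Reagents that add atoms: chlorotriethylsilane (CC[Si](Cl)(CC)CC)
Why: Routine silylation, so that after the coupling only the C8 hydroxyl is free for acylation and both primary silyl ethers can be oxidised together in step 9.

Step 7
Reactants: 6 1-{(2R,4S)-4-hydroxy-2,5-bis[(triethylsilyl)oxy]pentan-2-yl}cyclopropan-1-ol; 10 (Z)-triethyl[(3-iodobut-2-en-1-yl)oxy]silane
Product: 11 (2Z,7R,9S)-9-hydroxy-3,7-dimethyl-1,7,10-tris[(triethylsilyl)oxy]dec-2-en-6-one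
Conditions: Pd(OAc)2 (10 mol%), XPhos (20 mol%), Cs2CO3, toluene, 80 °C
Reagents that add atoms: none
Why: Palladium-catalysed ring-opening cross-coupling of a cyclopropanol (ketone homoenolate coupling): oxidative addition of the alkenyl iodide to zerovalent palladium, alkoxide exchange, β-carbon elimination and reductive elimination form the C3–C4 bond with retention of the (Z) geometry and unveil the C1 ketone.

Step 8
Reactants: 11 (2Z,7R,9S)-9-hydroxy-3,7-dimethyl-1,7,10-tris[(triethylsilyl)oxy]dec-2-en-6-one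
Product: 12 (2S,4R,8Z)-4,8-dimethyl-5-oxo-1,4,10-tris[(triethylsilyl)oxy]dec-8-en-2-yl 2-methylprop-2-enoate
Conditions: methacrylic anhydride, Et3N, DMAP (cat.), CH2Cl2, 0 °C to rt
Reagents that add atoms: methacrylic anhydride (C=C(C)C(=O)OC(=O)C(C)=C)
Why: DMAP-catalysed acyl transfer esterifies the only free hydroxyl (secondary, C8) with retention, drawing the γ-hydroxy ketone/lactol equilibrium to the open-chain ester.

Step 9
Reactants: 12 (2S,4R,8Z)-4,8-dimethyl-5-oxo-1,4,10-tris[(triethylsilyl)oxy]dec-8-en-2-yl 2-methylprop-2-enoate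
Product: 13 (2S,4R,8Z)-4,8-dimethyl-1,5,10-trioxo-4-[(triethylsilyl)oxy]dec-8-en-2-yl 2-methylprop-2-enoate
Conditions: (COCl)2 (6 equiv), DMSO, CH2Cl2, −78 to −35 °C; iPr2NEt, −78 to 0 °C
Reagents that add atoms: none
Why: Swern oxidation in which the two primary triethylsilyl ethers are cleaved in situ and oxidised to the C6 and C7 aldehydes while the tertiary silyl ether stays; low temperature and a hindered amine protect the α-acyloxy C8 centre and the (Z)-enal.

Step 10
Reactants: 14 methyl DL-serinate hydrochloride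
Product: 15 methyl O-[tert-butyl(dimethyl)silyl]-DL-serinate
Conditions: tBuMe2SiCl, imidazole, CH2Cl2, rt
Reagents that add atoms: tert-butylchlorodimethylsilane (CC(C)(C)[Si](C)(C)Cl)
Why: O-silylation of the primary alcohol (any N-silyl product hydrolyses on work-up); the racemate is used because this stereocentre is destroyed in step 11.

Step 11
Reactants: 15 methyl O-[tert-butyl(dimethyl)silyl]-DL-serinate
Product: 16 methyl 3-{[tert-butyl(dimethyl)silyl]oxy}-2-diazopropanoate
Conditions: isoamyl nitrite, AcOH (10 mol%), CHCl3, reflux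
Reagents that add atoms: 3-methylbutyl nitrite (CC(C)CCON=O)
Why: Diazotisation of an α-amino ester: N-nitrosation and loss of water give the ester-stabilised diazo compound.

Step 12
Reactants: 13 (2S,4R,8Z)-4,8-dimethyl-1,5,10-trioxo-4-[(triethylsilyl)oxy]dec-8-en-2-yl 2-methylprop-2-enoate; 16 methyl 3-{[tert-butyl(dimethyl)silyl]oxy}-2-diazopropanoate
Product: 17 methyl (4S,6R,10Z)-2-({[tert-butyl(dimethyl)silyl]oxy}methyl)-6,10-dimethyl-4-[(2-methylprop-2-enoyl)oxy]-3,7,12-trioxo-6-[(triethylsilyl)oxy]dodec-10-enoate (C2 epimers)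
Conditions: BF3·OEt2 (20 mol%), CH2Cl2, −78 °C
Reagents that add atoms: none
Why: Roskamp-type homologation (Lewis-acid-catalysed formal C–H insertion of an α-substituted diazo ester into an aldehyde): the diazo carbon adds to the most electrophilic carbonyl, the α-acyloxy C7 aldehyde, and a 1,2-hydride shift with loss of N2 gives the β-keto ester, leaving the conjugated enal and the ketone alone; the new C11 centre is planarised in step 13.

Step 13
Reactants: 17 methyl (4S,6R,10Z)-2-({[tert-butyl(dimethyl)silyl]oxy}methyl)-6,10-dimethyl-4-[(2-methylprop-2-enoyl)oxy]-3,7,12-trioxo-6-[(triethylsilyl)oxy]dodec-10-enoate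
Product: 18 methyl (2Z,4S,6R,10Z)-2-({[tert-butyl(dimethyl)silyl]oxy}methyl)-6,10-dimethyl-4-[(2-methylprop-2-enoyl)oxy]-7,12-dioxo-6-[(triethylsilyl)oxy]-3-{[(trifluoromethyl)sulfonyl]oxy}dodeca-2,10-dienoate
Conditions: LiN(SiMe3)2 (1.05 equiv), THF, −78 °C; PhNTf2, −78 to 0 °C
Reagents that add atoms: N-phenylbis(trifluoromethanesulfonimide) (O=S(=O)(N(c1ccccc1)S(=O)(=O)C(F)(F)F)C(F)(F)F)
Why: O-sulfonylation of the chelated lithium (Z)-enolate of the β-keto ester (by far the most acidic site) gives the enol triflate with the triflate cis to the ester, the geometry needed for lactonisation once the C6–C7 bond exists.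

Step 14
Reactants: 18 methyl (2Z,4S,6R,10Z)-2-({[tert-butyl(dimethyl)silyl]oxy}methyl)-6,10-dimethyl-4-[(2-methylprop-2-enoyl)oxy]-7,12-dioxo-6-[(triethylsilyl)oxy]-3-{[(trifluoromethyl)sulfonyl]oxy}dodeca-2,10-dienoate
Product: 20 (4Z,6R,8S,10R)-10,13-dihydroxy-8-(methacryloyloxy)-1-oxogermacra-4,7(11)-dien-12,6-olide, via ring-closed silyl ether 19 (not isolated)
Conditions: CrCl3 (20 mol%), NiCl2(dme) (5 mol%), 2,9-dimethyl-1,10-phenanthroline (6 mol%), Me3SiCl (3 equiv), LiCl, DMF, undivided cell, Al anode, Ni-foam cathode, constant current, 18 added over 10 h to 2 mM, rt; then 2 M HCl, THF, rt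
Reagents that add atoms: none
Why: Proposed new method: the cathode keeps a catalytic CrCl3/CrCl2 couple turning over while zerovalent nickel (formed from NiCl2 by divalent chromium) inserts into the electron-poor C7–OTf bond and passes the alkenyl group to chromium; the trivalent alkenylchromium then adds 1,2 to the tethered (Z)-enal at a potential far above that needed to reduce the enal, ketone or methacrylate, Me3SiCl releases chromium from the C6 alkoxide, and the acid work-up strips the three silyl groups so that the C6 hydroxyl, held cis to the ester, lactonises. The closest known chemistry is the intermolecular electrochemical Nozaki–Hiyama–Kishi alkenylation of aldehydes, the stoichiometric CrCl2/NiCl2 macrocyclisations of alkenyl halides, and butenolide formation from (Z)-β-halo acrylates and aldehydes; none has been used to close a medium carbocycle and a butenolide in one electrochemical step. C6 is set by the bought C8 centre: A(1,3) strain with the C13 silyloxymethyl group holds C8–H in the alkene plane, so C9 and the C8 oxygen lie on opposite faces; with C7 at a corner of the forming ten-membered ring, C5 is delivered on the face opposite C9, which gives the (6R) alkoxide with the C6 and C8 oxygens cis.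

Step 15
Reactants: 20 (4Z,6R,8S,10R)-10,13-dihydroxy-8-(methacryloyloxy)-1-oxogermacra-4,7(11)-dien-12,6-olide
Product: 21 (4Z,6R,8S,10R)-10,13-diacetoxy-8-(methacryloyloxy)-1-oxogermacra-4,7(11)-dien-12,6-olide (CNP0115165.2)
Conditions: Ac2O, Sc(OTf)3 (5 mol%), MeCN, −20 °C
Reagents that add atoms: acetic anhydride (CC(=O)OC(C)=O)
Why: Sc(OTf)3-catalysed acylation with Ac2O esterifies the primary allylic and the hindered tertiary alcohol in one operation under non-basic conditions, so the acidic C6–H next to the butenolide is not epimerised.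

**Compound list**

1 | (S)-5-(hydroxymethyl)dihydrofuran-2(3H)-one | OC[C@@H]1CCC(=O)O1 | starting material
2 | (S)-5-{[(triethylsilyl)oxy]methyl}dihydrofuran-2(3H)-one | O1[C@H](CO[Si](CC)(CC)CC)CCC1=O | intermediate
3 | (3R,5S)-3-methyl-5-{[(triethylsilyl)oxy]methyl}dihydrofuran-2(3H)-one | O1[C@H](CO[Si](CC)(CC)CC)C[C@@H](C)C1=O | intermediate
4 | sodium (3R,5S)-3-methyl-2-oxo-5-{[(triethylsilyl)oxy]methyl}tetrahydrofuran-3-olate | O1[C@H](CO[Si](CC)(CC)CC)C[C@@](C)([O-])C1=O.[Na+] | intermediate (not isolated)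
5 | (3R,5S)-3-methyl-3-[(triethylsilyl)oxy]-5-{[(triethylsilyl)oxy]methyl}dihydrofuran-2(3H)-one | O1[C@H](CO[Si](CC)(CC)CC)C[C@@](C)(O[Si](CC)(CC)CC)C1=O | intermediate
6 | 1-{(2R,4S)-4-hydroxy-2,5-bis[(triethylsilyl)oxy]pentan-2-yl}cyclopropan-1-ol | O[C@H](CO[Si](CC)(CC)CC)C[C@@](C)(O[Si](CC)(CC)CC)C1(O)CC1 | intermediate
7 | but-2-yn-1-ol | CC#CCO | starting material
8 | sodium 2,2-bis(2-methoxyethoxy)-3-methyl-2,5-dihydro-1,2-oxaluminol-2-uide | CC1=CCO[Al-]1(OCCOC)OCCOC.[Na+] | intermediate (not isolated)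
9 | (Z)-3-iodobut-2-en-1-ol | C/C(I)=C/CO | intermediate
10 | (Z)-triethyl[(3-iodobut-2-en-1-yl)oxy]silane | C/C(I)=C/CO[Si](CC)(CC)CC | intermediate
11 | (2Z,7R,9S)-9-hydroxy-3,7-dimethyl-1,7,10-tris[(triethylsilyl)oxy]dec-2-en-6-one | O[C@H](CO[Si](CC)(CC)CC)C[C@@](C)(O[Si](CC)(CC)CC)C(=O)CC/C(C)=C\CO[Si](CC)(CC)CC | intermediate
12 | (2S,4R,8Z)-4,8-dimethyl-5-oxo-1,4,10-tris[(triethylsilyl)oxy]dec-8-en-2-yl 2-methylprop-2-enoate | C=C(C)C(=O)O[C@H](CO[Si](CC)(CC)CC)C[C@@](C)(O[Si](CC)(CC)CC)C(=O)CC/C(C)=C\CO[Si](CC)(CC)CC | intermediate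
13 | (2S,4R,8Z)-4,8-dimethyl-1,5,10-trioxo-4-[(triethylsilyl)oxy]dec-8-en-2-yl 2-methylprop-2-enoate | C=C(C)C(=O)O[C@H](C=O)C[C@@](C)(O[Si](CC)(CC)CC)C(=O)CC/C(C)=C\C=O | intermediate
14 | methyl DL-serinate hydrochloride | COC(=O)C(N)CO.Cl | starting material
15 | methyl O-[tert-butyl(dimethyl)silyl]-DL-serinate | COC(=O)C(N)CO[Si](C)(C)C(C)(C)C | intermediate
16 | methyl 3-{[tert-butyl(dimethyl)silyl]oxy}-2-diazopropanoate | COC(=O)C(=[N+]=[N-])CO[Si](C)(C)C(C)(C)C | intermediate
17 | methyl (4S,6R,10Z)-2-({[tert-butyl(dimethyl)silyl]oxy}methyl)-6,10-dimethyl-4-[(2-methylprop-2-enoyl)oxy]-3,7,12-trioxo-6-[(triethylsilyl)oxy]dodec-10-enoate (C2 epimers) | C=C(C)C(=O)O[C@H](C(=O)C(CO[Si](C)(C)C(C)(C)C)C(=O)OC)C[C@@](C)(O[Si](CC)(CC)CC)C(=O)CC/C(C)=C\C=O | intermediate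
18 | methyl (2Z,4S,6R,10Z)-2-({[tert-butyl(dimethyl)silyl]oxy}methyl)-6,10-dimethyl-4-[(2-methylprop-2-enoyl)oxy]-7,12-dioxo-6-[(triethylsilyl)oxy]-3-{[(trifluoromethyl)sulfonyl]oxy}dodeca-2,10-dienoate | C=C(C)C(=O)O[C@H](/C(OS(=O)(=O)C(F)(F)F)=C(\CO[Si](C)(C)C(C)(C)C)C(=O)OC)C[C@@](C)(O[Si](CC)(CC)CC)C(=O)CC/C(C)=C\C=O | intermediate
19 | methyl (4Z,6R,8S,10R)-13-{[tert-butyl(dimethyl)silyl]oxy}-8-(methacryloyloxy)-1-oxo-10-[(triethylsilyl)oxy]-6-[(trimethylsilyl)oxy]germacra-4,7(11)-dien-12-oate (ester cis to C6 across C7=C11) | C=C(C)C(=O)O[C@H]1C[C@@](C)(O[Si](CC)(CC)CC)C(=O)CC/C(C)=C\[C@@H](O[Si](C)(C)C)/C1=C(/CO[Si](C)(C)C(C)(C)C)C(=O)OC | intermediate (not isolated)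
20 | (4Z,6R,8S,10R)-10,13-dihydroxy-8-(methacryloyloxy)-1-oxogermacra-4,7(11)-dien-12,6-olide | C=C(C)C(=O)O[C@H]1C[C@@](C)(O)C(=O)CC/C(C)=C\[C@H]2OC(=O)C(CO)=C12 | intermediate
21 | (4Z,6R,8S,10R)-10,13-diacetoxy-8-(methacryloyloxy)-1-oxogermacra-4,7(11)-dien-12,6-olide (CNP0115165.2) | C=C(C)C(=O)O[C@H]1C[C@@](C)(OC(C)=O)C(=O)CC/C(C)=C\[C@H]2OC(=O)C(COC(C)=O)=C12 | target

**Step count and risks**

Total step count: 15 (steps 5, 6, 10 and 11 make the two side reagents). Longest linear sequence: 11 steps (steps 1, 2, 3, 4, 7, 8, 9, 12, 13, 14, 15).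

Most likely to fail, first: step 7, together with the hindered Kulinkovich reaction of step 4 that feeds it. β-Hydride elimination of the palladium homoenolate to a vinyl ketone, or oxidation of the free C8 hydroxyl, could outrun the coupling. The fallback sets out from lactone 5 and iodide 10 and comes back at 11. Iodide 10 is lithiated (tBuLi, Et2O, −78 °C) and added to oxirane (BF3·OEt2) to give (3Z)-3-methyl-5-[(triethylsilyl)oxy]pent-3-en-1-ol F1. Iodination (I2, PPh3, imidazole) gives triethyl{[(2Z)-5-iodo-3-methylpent-2-en-1-yl]oxy}silane F2. Its organolithium (tBuLi, −78 °C) adds once to lactone 5, the tetrahedral intermediate surviving until work-up, and this delivers ketone 11 by plain nucleophilic acyl substitution without any cyclopropanol.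

Second: step 12. The β-silyloxy diazo ester may give epoxide or react sluggishly, and the enal must stay untouched. The fallback sets out from 13 and comes back at 17. Commercial methyl 3-{[tert-butyl(dimethyl)silyl]oxy}propanoate is converted (LiN(iPr)2, Me3SiCl, −78 °C) into its methyl trimethylsilyl ketene acetal F3. A BF3·OEt2-mediated Mukaiyama aldol with 13 at −78 °C, selective for the α-acyloxy aldehyde, gives β-hydroxy ester F4. Dess–Martin oxidation of the new carbinol gives β-keto ester 17.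

Third: step 14, the proposed new step. The strain of the ten-membered ring, the tetrasubstituted alkenyl triflate and the C6 selectivity are all untested. The fallback uses known chemistry only, sets out from lactone 5 and comes back at 20, closing the ring one bond away by metathesis.
- 3-Methylbut-3-en-1-ylmagnesium bromide adds once to 5 (THF, −78 °C) to give (6R,8S)-8-hydroxy-2,6-dimethyl-6,9-bis[(triethylsilyl)oxy]non-1-en-5-one F5.
- The conditions of steps 8, 9, 12 and 13 then give methacrylate ester F6, aldehyde F7, β-keto ester F8 and enol triflate F9.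
- A stoichiometric intermolecular Nozaki–Hiyama–Kishi reaction of F9 with acrolein (CrCl2 in excess, NiCl2 1 mol%, DMSO/THF; then 2 M HCl) gives vinyl butenolide diol F10 as C6 epimers. The (6R) epimer is carried on and the other is recycled by DBU equilibration at C6, so this fallback gives up the substrate control at C6 that the main route has.
- Ring-closing metathesis (second-generation Hoveyda–Grubbs catalyst, toluene, 80 °C, 1 mM) between the isopropenyl end and the C6 vinyl group closes the (Z)-trisubstituted ten-membered ring to give 20.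

**Further compounds**

F1 | step 7 | (3Z)-3-methyl-5-[(triethylsilyl)oxy]pent-3-en-1-ol | OCC/C(C)=C\CO[Si](CC)(CC)CC
F2 | step 7 | triethyl{[(2Z)-5-iodo-3-methylpent-2-en-1-yl]oxy}silane | ICC/C(C)=C\CO[Si](CC)(CC)CC
F3 | step 12 | tert-butyl{[3-methoxy-3-(trimethylsilyloxy)prop-2-en-1-yl]oxy}dimethylsilane (methyl trimethylsilyl ketene acetal) | COC(O[Si](C)(C)C)=CCO[Si](C)(C)C(C)(C)C
F4 | step 12 | methyl (4S,6R,10Z)-2-({[tert-butyl(dimethyl)silyl]oxy}methyl)-3-hydroxy-6,10-dimethyl-4-[(2-methylprop-2-enoyl)oxy]-7,12-dioxo-6-[(triethylsilyl)oxy]dodec-10-enoate (C2/C3 diastereomers) | C=C(C)C(=O)O[C@H](C(O)C(CO[Si](C)(C)C(C)(C)C)C(=O)OC)C[C@@](C)(O[Si](CC)(CC)CC)C(=O)CC/C(C)=C\C=O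
F5 | step 14 | (6R,8S)-8-hydroxy-2,6-dimethyl-6,9-bis[(triethylsilyl)oxy]non-1-en-5-one | O[C@H](CO[Si](CC)(CC)CC)C[C@@](C)(O[Si](CC)(CC)CC)C(=O)CCC(C)=C
F6 | step 14 | (2S,4R)-4,8-dimethyl-5-oxo-1,4-bis[(triethylsilyl)oxy]non-8-en-2-yl 2-methylprop-2-enoate | C=C(C)C(=O)O[C@H](CO[Si](CC)(CC)CC)C[C@@](C)(O[Si](CC)(CC)CC)C(=O)CCC(C)=C
F7 | step 14 | (2S,4R)-4,8-dimethyl-1,5-dioxo-4-[(triethylsilyl)oxy]non-8-en-2-yl 2-methylprop-2-enoate | C=C(C)C(=O)O[C@H](C=O)C[C@@](C)(O[Si](CC)(CC)CC)C(=O)CCC(C)=C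
F8 | step 14 | methyl (4S,6R)-2-({[tert-butyl(dimethyl)silyl]oxy}methyl)-6,10-dimethyl-4-[(2-methylprop-2-enoyl)oxy]-3,7-dioxo-6-[(triethylsilyl)oxy]undec-10-enoate | C=C(C)C(=O)O[C@H](C(=O)C(CO[Si](C)(C)C(C)(C)C)C(=O)OC)C[C@@](C)(O[Si](CC)(CC)CC)C(=O)CCC(C)=C
F9 | step 14 | methyl (2Z,4S,6R)-2-({[tert-butyl(dimethyl)silyl]oxy}methyl)-6,10-dimethyl-4-[(2-methylprop-2-enoyl)oxy]-7-oxo-6-[(triethylsilyl)oxy]-3-{[(trifluoromethyl)sulfonyl]oxy}undeca-2,10-dienoate | C=C(C)C(=O)O[C@H](/C(OS(=O)(=O)C(F)(F)F)=C(\CO[Si](C)(C)C(C)(C)C)C(=O)OC)C[C@@](C)(O[Si](CC)(CC)CC)C(=O)CCC(C)=C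
F10 | step 14 | (1S,3R)-3-hydroxy-1-[(2R)-4-(hydroxymethyl)-5-oxo-2-vinyl-2,5-dihydrofuran-3-yl]-3,7-dimethyl-4-oxooct-7-en-1-yl 2-methylprop-2-enoate | C=C(C)C(=O)O[C@H](C1=C(CO)C(=O)O[C@@H]1C=C)C[C@@](C)(O)C(=O)CCC(C)=C
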